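The enolised 5,6-dihydropyran-2,4-dione ring is read as a hydrogenated 4-hydroxy-2-pyrone. The ring oxygen O1 and the methyl-bearing carbon C6 are joined when the ester carbonyl oxygen of tert-butyl 3-oxohex-4-ynoate attacks its gold-activated alkyne in a 6-endo-dig closure; loss of isobutene gives the aromatic pyrone in one operation. The step exploits that C5–C6 of the lactone ring, after formal dehydrogenation, is the triple bond of an ynone whose β-carbon (C6) is electrophilic. Asymmetric hydrogenation then sets C6, and the ring is C3-acylated with a side chain assembled by anti-selective dianion allylation and a ruthenium Alder-ene coupling.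

Key step: step 2

Assumption: the (S)-configured diphosphine–ruthenium catalyst of the pyrone hydrogenation is taken to deliver the (6R)-lactone; should the sense prove opposite, the (R)-ligand is used.

Step 1
Reactants: 1 tert-butyl acetate; 2 ethyl but-2-ynoate
Product: 3 tert-butyl 3-oxohex-4-ynoate
Conditions: LiN(iPr)2 (2.2 equiv), THF, −78 °C; then 2 (1 equiv), −78 °C; 1 M HCl quench
Reagents that add atoms: none
Why: Crossed Claisen condensation, in which the lithium enolate of 1 adds to the ester carbonyl of 2 faster than to its conjugate position at −78 °C and the second equivalent of enolate deprotonates the β-keto ester as it forms, which prevents over-addition.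

Step 2
Reactants: 3 tert-butyl 3-oxohex-4-ynoate
Product: 4 4-hydroxy-6-methyl-2H-pyran-2-one
Conditions: (SPhos)AuNTf2 (2 mol%), MeNO2/AcOH (4:1), rt
Reagents that add atoms: none
Why: The cationic monovalent gold centre binds the alkyne of 3 and the ester carbonyl oxygen attacks the alkyne carbon remote from the ketone (the β-carbon of the ynone, the future C6) anti to gold, which forms the O1–C6 bond and closes the pyranone ring; the resulting tert-butyl oxocarbenium ion loses isobutene, protodeauration by acetic acid frees the catalyst and the pyran-2,4-dione tautomerises to aromatic 4. The closest known reaction type is the gold-catalysed cyclisation of tert-butyl 3-oxoalk-4-ynoates to 4-hydroxy-2-pyrones. The six-membered ring is closed in the 6-endo-dig mode. No stereocentre is formed, since C6 becomes sp2 and is converted into the (6R) centre only in step 3. The step needs 6-endo over 5-exo regioselectivity, which the polarisation of the ynone (conjugate position C6) and the reach of the ester carbonyl oxygen secure, and it needs O- rather than C-cyclisation, which is secured because C3 could only close three- or four-membered rings. Irreversible loss of isobutene and aromatisation should drive the closure to completion.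

Step 3
Reactants: 4 4-hydroxy-6-methyl-2H-pyran-2-one
Product: 5 (6R)-4-hydroxy-6-methyl-5,6-dihydro-2H-pyran-2-one
Conditions: Ru(OAc)2[(S)-3,5-tBu-MeO-BIPHEP] (0.5 mol%), HBF4·OEt2 (1 mol%), H2 (60 bar), iPrOH, 60 °C
Reagents that add atoms: none
Why: Asymmetric hydrogenation of the C5=C6 double bond of a 4-hydroxy-2-pyrone by a cationic ruthenium hydride bearing an atropisomeric diphosphine is a known reaction of this very substrate, in which the ligand selects the face of C6 that receives hydrogen and so sets the (6R) centre, while the C3=C4 enol double bond of the resulting vinylogous acid is not reduced.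

Step 4
Reactants: 6 (S)-2-methylbutanoic acid; 7 Meldrum's acid
Product: 10 tert-butyl (4S)-4-methyl-3-oxohexanoate, via acyl Meldrum's acid 8 (not isolated), via acylketene 9 (not isolated)
Conditions: DCC, DMAP, CH2Cl2, 0 °C to rt; then tBuOH, toluene, 90 °C
Reagents that add atoms: tert-butanol CC(C)(C)O
Why: DCC-mediated C-acylation of Meldrum's acid followed by thermal loss of acetone and CO2 to an acylketene that is trapped by tert-butanol is the standard Meldrum's acid synthesis of β-keto esters, and the α-stereocentre of 6 is not enolised under these neutral to weakly basic conditions, so it should be carried through as (4S).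

Step 5
Reactants: 10 tert-butyl (4S)-4-methyl-3-oxohexanoate
Product: 11 tert-butyl (3S,4S)-3-hydroxy-4-methylhexanoate
Conditions: RuCl2[(R)-BINAP] (0.5 mol%), H2 (50 bar), MeOH, 50 °C
Reagents that add atoms: none
Why: Noyori asymmetric hydrogenation of a β-keto ester, in which the ketone chelated to ruthenium through the ester is reduced under catalyst control by the (R)-BINAP complex to the (3S) carbinol, with the neighbouring (4S) centre left untouched under the neutral conditions.

Step 6
Reactants: 11 tert-butyl (3S,4S)-3-hydroxy-4-methylhexanoate; 12 allyl bromide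
Product: 13 tert-butyl (2R,3R,4S)-3-hydroxy-4-methyl-2-(prop-2-en-1-yl)hexanoate
Conditions: LiN(iPr)2 (2.2 equiv), THF, −78 to −20 °C; then 12, DMPU, −78 to 0 °C; 1 M HCl quench at 0 °C
Reagents that add atoms: none
Why: Fráter–Seebach alkylation, in which the lithium alkoxide-enolate dianion forms a six-membered chelate that is allylated on the face away from the C3 substituent, so the new C2 centre is set anti to the hydroxyl, which corresponds to (2R).

Step 7
Reactants: 13 tert-butyl (2R,3R,4S)-3-hydroxy-4-methyl-2-(prop-2-en-1-yl)hexanoate; 14 methyl pent-4-ynoate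
Product: 15 1-tert-butyl 9-methyl (2R,3E)-2-[(1R,2S)-1-hydroxy-2-methylbutyl]-6-methylidenenon-3-enedioate
Conditions: [CpRu(MeCN)3]PF6 (10 mol%), 14 (1.5 equiv), acetone, rt
Reagents that add atoms: none
Why: Ruthenium-catalysed Alder-ene type alkene–alkyne coupling, in which oxidative cyclisation of both partners on the cationic cyclopentadienylruthenium centre gives a ruthenacyclopentene that undergoes β-hydride elimination from the allylic CH2 of 13 and reductive elimination to the branched 1,4-diene with an E double bond, leaving all three stereocentres untouched because the hydrogen that migrates does not come from C2.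

Step 8
Reactants: 15 1-tert-butyl 9-methyl (2R,3E)-2-[(1R,2S)-1-hydroxy-2-methylbutyl]-6-methylidenenon-3-enedioate
Product: 16 (6E,8R)-9-tert-butoxy-8-[(1R,2S)-1-hydroxy-2-methylbutyl]-4-methylidene-9-oxonon-6-enoic acid
Conditions: LiOH·H2O (1.5 equiv), THF/H2O (3:1), 0 °C; then 1 M HCl to pH 3
Reagents that add atoms: lithium hydroxide [Li+].[OH-]
Why: Chemoselective saponification, since hydroxide attacks the unhindered methyl ester whereas the α-branched tert-butyl ester is inert to aqueous LiOH at 0 °C and the weak base does not enolise the ester next to the alkene.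

Step 9
Reactants: 16 (6E,8R)-9-tert-butoxy-8-[(1R,2S)-1-hydroxy-2-methylbutyl]-4-methylidene-9-oxonon-6-enoic acid; 5 (6R)-4-hydroxy-6-methyl-5,6-dihydro-2H-pyran-2-one
Product: 18 tert-butyl ester of the target acid, via enol ester 17 (not isolated)
Conditions: DCC (1.2 equiv), DMAP (0.3 equiv), CH2Cl2, 0 °C to rt
Reagents that add atoms: none
Why: Carbodiimide O-acylation of the acidic enol of 5 followed by DMAP-mediated O-to-C acyl migration (an acyl Fries-type rearrangement known for 4-hydroxy-5,6-dihydropyran-2-ones) places the acyl group on C3, the hindered secondary hydroxyl of 16 being much less nucleophilic than the enolate of 5 and the C6 centre being unaffected.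

Step 10
Reactants: 18 tert-butyl ester of the target acid
Product: 20 CNP0221901.1, via tris(trimethylsilyl) derivative 19 (not isolated)
Conditions: Me3SiOTf (4 equiv), 2,6-lutidine (6 equiv), CH2Cl2, 0 °C; then 0.5 M aq. citric acid/THF, rt
Reagents that add atoms: none
Why: Silyl triflate-mediated cleavage of a tert-butyl ester, in which O-silylation of the ester carbonyl releases the tert-butyl cation as isobutene under lutidine buffering so that no strong protic acid meets the skipped diene, and the silyl ester, silyl ether and silyl enol ether of 19 are hydrolysed on mild aqueous work-up without touching any stereocentre.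

Compound list
1 | tert-butyl acetate | CC(=O)OC(C)(C)C | starting material
2 | ethyl but-2-ynoate | CC#CC(=O)OCC | starting material
3 | tert-butyl 3-oxohex-4-ynoate | CC#CC(=O)CC(=O)OC(C)(C)C | intermediate
4 | 4-hydroxy-6-methyl-2H-pyran-2-one | CC1=CC(O)=CC(=O)O1 | intermediate
5 | (6R)-4-hydroxy-6-methyl-5,6-dihydro-2H-pyran-2-one | O=C1C=C(O)C[C@@H](C)O1 | intermediate
6 | (S)-2-methylbutanoic acid | CC[C@H](C)C(=O)O | starting material
7 | Meldrum's acid (2,2-dimethyl-1,3-dioxane-4,6-dione) | CC1(C)OC(=O)CC(=O)O1 | starting material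
8 | 5-[(2S)-1-hydroxy-2-methylbutylidene]-2,2-dimethyl-1,3-dioxane-4,6-dione (acyl Meldrum's acid) | CC[C@H](C)C(O)=C1C(=O)OC(C)(C)OC1=O | intermediate
9 | (4S)-4-methylhex-1-ene-1,3-dione (acylketene) | CC[C@H](C)C(=O)C=C=O | intermediate
10 | tert-butyl (4S)-4-methyl-3-oxohexanoate | CC[C@H](C)C(=O)CC(=O)OC(C)(C)C | intermediate
11 | tert-butyl (3S,4S)-3-hydroxy-4-methylhexanoate | CC[C@H](C)[C@@H](O)CC(=O)OC(C)(C)C | intermediate
12 | allyl bromide (3-bromoprop-1-ene) | C=CCBr | starting material
13 | tert-butyl (2R,3R,4S)-3-hydroxy-4-methyl-2-(prop-2-en-1-yl)hexanoate | C=CC[C@@H](C(=O)OC(C)(C)C)[C@H](O)[C@@H](C)CC | intermediate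
14 | methyl pent-4-ynoate | C#CCCC(=O)OC | starting material
15 | 1-tert-butyl 9-methyl (2R,3E)-2-[(1R,2S)-1-hydroxy-2-methylbutyl]-6-methylidenenon-3-enedioate | C=C(C/C=C/[C@@H](C(=O)OC(C)(C)C)[C@H](O)[C@@H](C)CC)CCC(=O)OC | intermediate
16 | (6E,8R)-9-tert-butoxy-8-[(1R,2S)-1-hydroxy-2-methylbutyl]-4-methylidene-9-oxonon-6-enoic acid | C=C(C/C=C/[C@@H](C(=O)OC(C)(C)C)[C@H](O)[C@@H](C)CC)CCC(=O)O | intermediate
17 | enol ester of acid 16 on the C4 oxygen of pyranone 5, (6R)-6-methyl-2-oxo-5,6-dihydro-2H-pyran-4-yl ester | C=C(C/C=C/[C@@H](C(=O)OC(C)(C)C)[C@H](O)[C@@H](C)CC)CCC(=O)OC1=CC(=O)O[C@H](C)C1 | intermediate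
18 | tert-butyl (2R,3E)-2-[(1R,2S)-1-hydroxy-2-methylbutyl]-9-[(6R)-4-hydroxy-6-methyl-2-oxo-5,6-dihydro-2H-pyran-3-yl]-6-methylidene-9-oxonon-3-enoate | C=C(C/C=C/[C@@H](C(=O)OC(C)(C)C)[C@H](O)[C@@H](C)CC)CCC(=O)C1=C(O)C[C@@H](C)OC1=O | intermediate
19 | tris(trimethylsilyl) derivative of 20 (silyl ester, C3' silyl ether, C4 silyl enol ether) | C=C(C/C=C/[C@@H](C(=O)O[Si](C)(C)C)[C@H](O[Si](C)(C)C)[C@@H](C)CC)CCC(=O)C1=C(O[Si](C)(C)C)C[C@@H](C)OC1=O | intermediate
20 | CNP0221901.1, (2R,3E)-2-[(1R,2S)-1-hydroxy-2-methylbutyl]-9-[(6R)-4-hydroxy-6-methyl-2-oxo-5,6-dihydro-2H-pyran-3-yl]-6-methylidene-9-oxonon-3-enoic acid | C=C(C/C=C/[C@@H](C(=O)O)[C@H](O)[C@@H](C)CC)CCC(=O)C1=C(O)C[C@@H](C)OC1=O | target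

Total step count: 10. Longest linear sequence: 7 steps (steps 4 to 10, from 6).

Steps most likely to fail

1. Step 7. The chelating β-hydroxy ester of 13 may sequester the ruthenium catalyst, and the branched-to-linear regiocontrol of ruthenacycle formation may erode with this β-branched alkene. The fallback sets out from 13 and 14 and returns at 15, replacing the ene coupling by C–H oxidation and cross-coupling. Palladium-catalysed linear allylic C–H acetoxylation of 13 (Pd(OAc)2, benzoquinone, DMSO/AcOH, 40 °C) should give the allylic acetate tert-butyl (2R,3E)-5-acetoxy-2-[(1R,2S)-1-hydroxy-2-methylbutyl]pent-3-enoate F1. Stannylcupration of 14 (Me3SnCu·SMe2, MeOH, THF, −63 °C) should give the internal alkenylstannane methyl 4-(trimethylstannyl)pent-4-enoate F2. Stille coupling of F1 with F2 (Pd2(dba)3, LiCl, DMF, rt) at the unhindered allyl terminus should then give 15.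

2. Step 9. The free secondary hydroxyl of 16 may be acylated in competition with the enol of 5, and the O-to-C acyl migration may stall at the enol ester. The fallback sets out from 5 and returns at 18 by reversing the order of fragment union. Pyranone 5 is acylated with pent-4-ynoic acid (DCC, DMAP, CH2Cl2), which carries no hydroxyl, through the enol ester (6R)-6-methyl-2-oxo-5,6-dihydro-2H-pyran-4-yl pent-4-ynoate F3 to (6R)-4-hydroxy-6-methyl-3-(pent-4-ynoyl)-5,6-dihydro-2H-pyran-2-one F4. F4 is then coupled with 13 under the ene conditions of step 7 to give 18 directly.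

3. Step 10. Ionisation of the hindered tert-butyl ester may be slow, and acid generated in the flask may isomerise the skipped diene or let the tert-butyl cation add to an alkene. The fallback sets out from 13 and returns at 20 by exchanging the ester before the diene exists.
   - 13 is cleaved with CF3CO2H/CH2Cl2 to (2R,3R,4S)-3-hydroxy-4-methyl-2-(prop-2-en-1-yl)hexanoic acid F5.
   - F5 is esterified with 2-(trimethylsilyl)ethanol (DCC, DMAP) to 2-(trimethylsilyl)ethyl (2R,3R,4S)-3-hydroxy-4-methyl-2-(prop-2-en-1-yl)hexanoate F6.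
   - F6 is taken through the chemistry of steps 7 to 9: ene coupling with 14 to the diene diester F7, LiOH saponification to the acid F8, and acylation of 5 through the enol ester F9 to the 3-acyl pyranone 2-(trimethylsilyl)ethyl ester F10.
   - F10 is unmasked with fluoride ((Me2N)3S+ Me3SiF2−, DMF, 0 °C) to give 20.

Further compounds
F1 | step 7 | tert-butyl (2R,3E)-5-acetoxy-2-[(1R,2S)-1-hydroxy-2-methylbutyl]pent-3-enoate | CC(=O)OC/C=C/[C@@H](C(=O)OC(C)(C)C)[C@H](O)[C@@H](C)CC
F2 | step 7 | methyl 4-(trimethylstannyl)pent-4-enoate | C=C(CCC(=O)OC)[Sn](C)(C)C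
F3 | step 9 | (6R)-6-methyl-2-oxo-5,6-dihydro-2H-pyran-4-yl pent-4-ynoate | C#CCCC(=O)OC1=CC(=O)O[C@H](C)C1
F4 | step 9 | (6R)-4-hydroxy-6-methyl-3-(pent-4-ynoyl)-5,6-dihydro-2H-pyran-2-one | C#CCCC(=O)C1=C(O)C[C@@H](C)OC1=O
F5 | step 10 | (2R,3R,4S)-3-hydroxy-4-methyl-2-(prop-2-en-1-yl)hexanoic acid | C=CC[C@@H](C(=O)O)[C@H](O)[C@@H](C)CC
F6 | step 10 | 2-(trimethylsilyl)ethyl (2R,3R,4S)-3-hydroxy-4-methyl-2-(prop-2-en-1-yl)hexanoate | C=CC[C@@H](C(=O)OCC[Si](C)(C)C)[C@H](O)[C@@H](C)CC
F7 | step 10 | 9-methyl 1-[2-(trimethylsilyl)ethyl] (2R,3E)-2-[(1R,2S)-1-hydroxy-2-methylbutyl]-6-methylidenenon-3-enedioate | C=C(C/C=C/[C@@H](C(=O)OCC[Si](C)(C)C)[C@H](O)[C@@H](C)CC)CCC(=O)OC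
F8 | step 10 | (6E,8R)-8-[(1R,2S)-1-hydroxy-2-methylbutyl]-4-methylidene-9-oxo-9-[2-(trimethylsilyl)ethoxy]non-6-enoic acid | C=C(C/C=C/[C@@H](C(=O)OCC[Si](C)(C)C)[C@H](O)[C@@H](C)CC)CCC(=O)O
F9 | step 10 | enol ester of F8 on the C4 oxygen of 5 | C=C(C/C=C/[C@@H](C(=O)OCC[Si](C)(C)C)[C@H](O)[C@@H](C)CC)CCC(=O)OC1=CC(=O)O[C@H](C)C1
F10 | step 10 | 2-(trimethylsilyl)ethyl ester of 20 | C=C(C/C=C/[C@@H](C(=O)OCC[Si](C)(C)C)[C@H](O)[C@@H](C)CC)CCC(=O)C1=C(O)C[C@@H](C)OC1=O
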